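The runs are simulated on assumed constants.

A percentage point of the Z charged to west, the flask in question, is 1.00 mM, and I kept every count in that unit. Z is the substrate, J the product and E the catalyst as charged.

- west: Z 0.10 M; E 20 µM; temperature 37 °C; the very flask that is asked about, followed so far
- flask: Z 0.10 M; E 20 µM; temperature 37 °C; time 8.0 h

- west (time / h: J / %, Z / %): 1.00: 16.3, 54.7; 2.50: 42.7, 18.8; 3.00: 47.1, 15.0; 5.00: 50.5, 10.5; 6.00: 49.9, 9.8; 8.00: 50.6, 10.0

(each reading ± 0.5 percentage points)

- zeta: at 8.0 h take out 90 % of the J then present, then wait 4.0 h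
- epsilon: change nothing and wait 4.0 h more
- delta: at 8.0 h add E, 100 % of the amount charged, then wait 4.0 h

- J taken out counts as made
- the analysis behind the earlier runs scatters by 0.5 percentage points, standard deviation
- additions bring no volume worth counting

* J, in percent of the Z first charged, at 8.0 h
* the remedy with the largest gain of J, or "none" below 2 percentage points (zeta / epsilon / delta / none)
* J present, with what was taken out counted in, in percent of the Z first charged, after zeta
* J present, with what was taken out counted in, in percent of the Z first charged, after delta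

At the bench, a run that goes flat with Z left is read as thermodynamic control, and its last J/Z is taken as an equilibrium ratio. For west I wrote R = 5.06, the plateau ratio, J over Z at the last reading. The rule has a border, and the ratio shows it. In west, J/Z read 3.14 at 3.00 h, below R, then 4.81 at 5.00 h and 5.09 at 6.00 h. So I trusted the readings from about 5.00 h on. A second limit was that 39.4 % of the charge stood in neither Z nor J, and I assumed it stayed out.

If R holds, taking out a share x of J lets the remaining Z and J share out again at R, for a gain of x·J·Z/(J+Z). For zeta in west I reckoned 7.5 percentage points, above the margin of 2 points, which puts g1 at 58.1 %. A catalyst moves no equilibrium ratio, so I expected nothing from delta and chose zeta.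

The forecast read the plateau otherwise: “this looks like catalyst death, not equilibrium”. It gave now 50.3 %, best delta, g1 50.5 % and g3 90 %.

West gave 50.1 % at 8.0 h. Zeta brought 57.1 %, a gain of 6.9 points, the largest. Epsilon changed J by −1.4 points, and delta brought 48.7 %, a change of −1.5 points.

    G ⇌ Q + J (K = 0.0550 M, k = 3.40 s⁻¹, Ea = 75.0 kJ mol⁻¹, ΔH = −22.0 kJ mol⁻¹)
    Z + Q ⇌ G (K = 94.0 M⁻¹, k = 42.0 M⁻¹ s⁻¹, Ea = 38.0 kJ mol⁻¹, ΔH = −38.0 kJ mol⁻¹)
    Q → D (k = 3.20 × 10⁻⁶ s⁻¹, Ea = 273 kJ mol⁻¹)
    2 Z → X (k = 6.50 × 10⁻⁴ M⁻¹ s⁻¹, Ea = 81.0 kJ mol⁻¹)
    E → Q (k = 1.10 × 10⁻⁴ s⁻¹, Ea = 91.0 kJ mol⁻¹)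
    (constants at 37 °C)

West at 8.00 h held 48.5 % of its catalyst as Q, 44.0 % as G, 3.29 % as D and 4.21 % as E. The main reason for the J missing from west is the reaction of two Z to X: the west run without that step gives 83.7 % of J, against 50.1 % with it. Zeta's gain in west was 6.9 points, against my 7.5 points. In the neighbour flask charged with 0.17 M of Z, R times its 7.06 % of Z gives 35.7 % of J, and that flask held 38.0 %.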